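Ring positions are numbered as in the target throughout: C1 is the alkene carbon that carries the exocyclic C7H2O unit, C2 bears OBz, C3 OAc, C4 OH, C5 OH, and C6 is the alkene CH.

## Analysis of the target

The target 13 is a single cyclohexene ring in which C1=C6 is the only ring alkene, C1 carries the C7H2OBz arm, and C2 to C5 form an unbroken run of four oxygenated stereocentres. O2 and O3 are trans, O3 and O4 are cis, and O4 and O5 are trans; the absolute configuration is 2S,3S,4S,5R in this numbering, which is (3R,4S,5S,6S) in the systematic name. The five oxygens are in three different states: a primary allylic benzoate (O7), a secondary allylic benzoate (O2), an acetate (O3) and two free hydroxyls (O4, and the allylic O5). Acyl groups can migrate between neighbouring oxygens under base (O3 to O4, O2 to O3), and every intermediate at the dienol or dienone oxidation level can aromatise by losing an oxygen substituent. The carbon skeleton is trivial, so the real difficulty is telling five oxygens apart and controlling four contiguous stereocentres on a monocyclic ring that has no ring fusion to bias its faces. The strategy rests on the fact that C2 and C5 are para-related oxygenated carbons on either side of C1=C6. A precursor with a second alkene at C3=C4, a carbonyl at C2 and a ketal at C5 is therefore a 2-substituted p-quinone 4-monoketal. One catalytically set carbinol at C2 can then be relayed to C3 and C4 (anti dihydroxylation) and from there to C5 (hydroxyl-directed reduction), and the axial or equatorial character of O3 and O4 in the half-chair decides where the acetate goes.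

## Retrosynthetic reasoning

**O3–acetyl bond.** Target 13 is cut at the O3–C(acetyl) bond and traced to triol 11 through the cyclic orthoacetate 12 spanning O3 and O4. The cut is made here because only the cis pair O3/O4 can close a five-membered orthoester, and opening such a ring leaves the ester on the axial oxygen. O3 is axial in the half-chair in which the C2 benzoate is pseudoaxial, away from C7. This avoids any protecting group on O4 and O5; the forward step has to deliver one acetyl group to one of three free secondary hydroxyls.

**C5–H bond.** Triol 11 is traced to enone 10 by removing the hydride at C5. The C5 carbinol is the natural last stereocentre because both O3 and O4 sit on the face opposite to the required O5, so a hydride carried by either of them arrives from the correct side. The forward step has to give 1,2-reduction with hydride delivery syn to O3 and O4.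

**C5=O to the ketal.** Enone 10 is traced to the dimethyl ketal 9. The ketal is the form in which C5 is carried through all earlier steps, because a free carbonyl at C5 next to a dienyl system would tautomerise to an arene. The forward step is a mild hydrolysis that must not dehydrate the β-hydroxy ketone.

**C3–O and C4–O bonds (key disconnection).** Diol 9 is cut at both C–O bonds and traced to dienyl benzoate 7. The two hydroxyls are cis to each other and trans to O2, which is exactly what one suprafacial oxygen transfer to C3=C4 from the face opposite the C2 ester gives. Cutting here removes two stereocentres at once and leaves a flat, symmetric-looking diene whose only stereocentre is C2. The forward step needs site selectivity for C3=C4 over C1=C6 and facial selectivity anti to O2.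

**O2–benzoyl bond and C2–H bond.** Benzoate 7 is traced to dienol 6 and benzoyl chloride 4, and 6 to dienone 5 by removing the C2 hydride. This is the only point where absolute configuration enters, and it is set by a catalyst that distinguishes the substituted C1 flank of the carbonyl from the unsubstituted C3 flank.

**O7–benzoyl bond.** Dienone 5 is traced to the primary alcohol 3 and 4. The benzoate is put on before the reduction so that the catalyst meets no free hydroxyl and so that the O7 ester later deactivates C1=C6.

**Dearomatisation.** Quinone monoketal 3 is traced to phenol 2. The para-methoxy group of 2 becomes one arm of the ketal, and the phenolic carbon becomes C2.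

**Benzylic C–H bond.** Phenol 2 is traced to the commercial aldehyde 1 by a simple carbonyl reduction.

## Alternatives that were turned down

**Alternative 1:** The C4–O and C5–O bonds are traced to an oxirane, 4-bromo-7-oxabicyclo[4.1.0]hept-4-ene-2,3-diol (A1). In A1, C1 carries bromine in place of C7, and O2, O3 and the epoxide oxygen lie on one face. A1 comes from (1S,2S)-3-bromocyclohexa-3,5-diene-1,2-diol (A2), the product of enzymatic arene cis-dihydroxylation.
- Forward key step: a peracid (m-chloroperbenzoic acid) epoxidises C4=C5 of A2 syn to the allylic C3 hydroxyl by hydrogen-bonded delivery.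
- For it: A2 is a single enantiomer from the enzyme, the bromine makes C1=C6 too electron-poor to compete (site selectivity is essentially built in), and the vinyl bromide is a handle for C7. On enantiopurity and on site selectivity this route is stronger than the chosen one.
- Against it: A2 has O2 and O3 cis, whereas the target has them trans, so C2 must be inverted late, in a molecule that already carries several other hydroxyls. After opening A1 at the allylic C5, four secondary hydroxyls are free at once and must be told apart. C7 must still be attached by a palladium-catalysed step. Both A2 and A1 aromatise readily by loss of water under the acidic conditions a peracid creates.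
- Comparison: the chosen route offers C2 with the correct configuration from the first stereogenic step, C7 in place from the start, and only ester groups that the target itself contains. That is worth more here than the guaranteed site selectivity.

**Alternative 2:** The C1–C2 ring bond is cut. The product of the closure is the bicyclic ester A3 (methyl 7-(tert-butyldimethylsilyloxy)-4-hydroxy-2,2-dimethyl-3a,4,7,7a-tetrahydro-1,3-benzodioxole-5-carboxylate, with the target configuration at C2 to C5). It is formed from the acyclic aldehyde enoate A4, which is made from D-arabinose (A5).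
- Forward key step: PMe3 adds to C6 of the enoate of A4, the resulting enolate carbon C1 attacks the C2 aldehyde, and loss of the phosphine restores C1=C6 (intramolecular Morita–Baylis–Hillman reaction).
- For it: C3, C4 and C5 come from the pentose with certain absolute configuration. C7 is at the ester level, so the ring alkene is formed exactly where needed and cannot be confused with another. Only C2 is new. On certainty of three of the four stereocentres it is stronger than the chosen route.
- Against it: turning A5 into A4 needs a long run of protecting-group steps (acetonide on one diol, silyl on one hydroxyl, chain extension at one end, oxidation at the other). The new C2 carbinol is set only by substrate control in a reversible aldol step. The α-alkoxy aldehyde of A4 can epimerise, and the γ-silyloxy group can be eliminated from the phosphonium enolate. After A3 the ester must still be reduced and silyl and acetonide groups removed before the same final acetylation problem is met.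
- Comparison: the route would be roughly half as long again as the nine steps chosen. The chosen route gives a reagent-controlled C2 and no protecting groups foreign to the target.

**Alternative 3:** The C5–C6 bond is cut. The product is cyclohexanone A6 (C1 ketone, C6 methylene, free C5 hydroxyl, O2 as a 4-methoxybenzyl ether, O3/O4 as an acetonide), formed from methyl 6-deoxy-2,3-O-isopropylidene-4-O-(4-methoxybenzyl)-α-L-lyxo-hex-5-enopyranoside (A7).
- Forward key step: catalytic Hg(OCOCF3)2 (divalent mercury) in aqueous acetone hydroxymercurates the exocyclic enol ether of A7, the pyranoside opens to a keto aldehyde, and the mercury enolate at C6 adds to the C5 aldehyde (Ferrier carbocyclisation).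
- For it: A6 has all four oxygenated stereocentres of the target, three from the sugar and C5 from a chair-controlled aldol whose preference is predictable. On relative stereocontrol it is at least as strong as the chosen route.
- Against it: A6 lacks both C7 and the C1=C6 alkene. They must be built at the C1 ketone by a one-carbon addition and a regioselective elimination toward C6, in competition with β-elimination of O5. The L-configured hexose series needed for A7 is not a cheap pool. Mercury is used, and the benzyl-type ether and the acetonide must be exchanged for the esters of the target.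
- Comparison: the sequence would be well over a dozen steps. The chosen route has the full carbon skeleton after its first step and sets all stereochemistry in three operations.

Key step: step 6

Assumption: in the oxazaborolidine reduction (step 4) the C1 flank of dienone 5, which carries the CH2OBz group on the α-carbon, is taken to behave as the large group. The (S)-catalyst is chosen on that basis, and its enantiomer would be used if the substrate did not follow the usual model.

## Route

Step 1
Reactants: 1 2-hydroxy-5-methoxybenzaldehyde
Product: 2 2-(hydroxymethyl)-4-methoxyphenol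
Conditions: NaBH4, MeOH, 0 °C to rt; aq. NH4Cl
Reagents that add atoms: none
Why: Borohydride reduction of an aryl aldehyde to the benzylic alcohol; the phenol and the aryl ether are inert and no stereocentre is formed.

Step 2
Reactants: 2 2-(hydroxymethyl)-4-methoxyphenol
Product: 3 2-(hydroxymethyl)-4,4-dimethoxycyclohexa-2,5-dien-1-one
Conditions: PhI(OAc)2 (1.1 equiv), MeOH, 0 °C; aq. NaHCO3 work-up
Reagents that add atoms: methanol, CO
Why: Oxidative dearomatisation of a p-methoxyphenol with a trivalent iodine reagent: ligand exchange of the phenol at iodine, loss of iodobenzene and capture of the electron-poor ring by methanol at the methoxy-bearing para carbon, where the existing OMe best stabilises positive charge, gives the quinone monoketal. The primary alcohol is a bystander under these conditions.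

Step 3
Reactants: 3 2-(hydroxymethyl)-4,4-dimethoxycyclohexa-2,5-dien-1-one; 4 benzoyl chloride
Product: 5 (3,3-dimethoxy-6-oxocyclohexa-1,4-dien-1-yl)methyl benzoate
Conditions: BzCl (1.1 equiv), pyridine, CH2Cl2, 0 °C
Reagents that add atoms: benzoyl chloride (4), O=C(Cl)c1ccccc1
Why: Acylation of the only hydroxyl, a primary allylic alcohol, with an acid chloride and an amine base; the basic medium keeps the ketal intact, and no nucleophilic catalyst is used so that nothing adds to the dienone.

Step 4
Reactants: 5 (3,3-dimethoxy-6-oxocyclohexa-1,4-dien-1-yl)methyl benzoate
Product: 6 [(6R)-6-hydroxy-3,3-dimethoxycyclohexa-1,4-dien-1-yl]methyl benzoate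
Conditions: (S)-1-methyl-3,3-diphenyltetrahydro-1H,3H-pyrrolo[1,2-c][1,3,2]oxazaborole ((S)-Me-CBS, 15 mol %), BH3·SMe2 (1.0 equiv), THF, −30 °C; MeOH, then aq. NaHCO3; crude product used at once
Reagents that add atoms: none
Why: Corey–Bakshi–Shibata reduction of an α-substituted cross-conjugated dienone: the catalyst binds BH3 at nitrogen and the carbonyl oxygen at boron on the lone pair anti to the larger C1 flank, and hydride passes to one face of C2 through the six-membered transition state, which by the usual model gives the (R)-carbinol from the (S)-catalyst. Enones are reduced in the 1,2-sense under these conditions, the benzoate is inert to borane at −30 °C, and the basic work-up avoids acid-induced loss of methanol and aromatisation of the dienol ketal.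

Step 5
Reactants: 6 [(6R)-6-hydroxy-3,3-dimethoxycyclohexa-1,4-dien-1-yl]methyl benzoate; 4 benzoyl chloride
Product: 7 [(6R)-6-(benzoyloxy)-3,3-dimethoxycyclohexa-1,4-dien-1-yl]methyl benzoate
Conditions: BzCl (1.2 equiv), pyridine, DMAP (cat.), CH2Cl2, 0 °C
Reagents that add atoms: benzoyl chloride (4), O=C(Cl)c1ccccc1
Why: DMAP-catalysed acylation of the secondary doubly allylic alcohol on oxygen; no bond to C2 is broken, so the configuration is retained, and the basic medium protects the acid-labile dienyl ketal, which should be kept cold and free of acid.

Step 6
Reactants: 7 [(6R)-6-(benzoyloxy)-3,3-dimethoxycyclohexa-1,4-dien-1-yl]methyl benzoate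
Product: 9 [(4R,5S,6S)-6-(benzoyloxy)-4,5-dihydroxy-3,3-dimethoxycyclohex-1-en-1-yl]methyl benzoate, via cyclic osmate ester 8 (not isolated)
Conditions: OsO4 (3 mol %), NMO (1.1 equiv), acetone/H2O 8:1, 0 °C
Reagents that add atoms: osmium tetroxide, O=[Os](=O)(=O)=O; N-methylmorpholine N-oxide, C[N+]1([O-])CCOCC1; water, O
Why: OsO4 adds across C3=C4 in a concerted [3+2] cycloaddition to give the cyclic osmate ester 8 (hexavalent osmium), which is hydrolysed in the aqueous medium to diol 9 while the amine oxide returns the metal to OsO4; this is the Upjohn cis-dihydroxylation, and the closest known reaction type is the substrate-controlled osmylation of cyclic allylic ethers and esters, which takes place anti to the allylic oxygen. No ring is closed in the product, because the five-membered osmate ring of 8 is only transient. C3 and C4 are formed together and suprafacially, so their hydroxyls are necessarily cis, and their configuration relative to C2 is controlled by the C2 benzoate: the reagent approaches the nearly flat 1,4-diene from the face opposite this pseudoaxial ester, placing both new hydroxyls trans to O2. The gem-dimethoxy carbon C5 has one methoxy group on each face and does not bias the approach. Site selectivity between the two alkenes is needed: C1=C6 is trisubstituted, is flanked at C1 by both the C2 benzoate and the C7 benzoate, and is deactivated inductively by three allylic C–O carbons instead of two, so the cis-disubstituted C3=C4 should react first. A second dihydroxylation is limited by using close to one equivalent of co-oxidant at 0 °C and stopping when 7 is consumed. The benzoates and the ketal are stable in the nearly neutral medium, although migration of the O2 benzoate to O3 has to be watched.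

Step 7
Reactants: 9 [(4R,5S,6S)-6-(benzoyloxy)-4,5-dihydroxy-3,3-dimethoxycyclohex-1-en-1-yl]methyl benzoate
Product: 10 [(4R,5S,6S)-6-(benzoyloxy)-4,5-dihydroxy-3-oxocyclohex-1-en-1-yl]methyl benzoate
Conditions: CF3CO2H/H2O 1:1, CH2Cl2, 0 °C
Reagents that add atoms: water, O
Why: Acid-catalysed hydrolysis of the allylic dimethyl ketal through the alkene-stabilised oxocarbenium ion and its hemiketal gives the conjugated C5 ketone; esters and secondary hydroxyls are untouched in cold dilute acid and no stereocentre is involved. Short exposure at 0 °C is chosen to avoid dehydration of the β-hydroxy ketone (loss of O3), which would lead to an arene.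

Step 8
Reactants: 10 [(4R,5S,6S)-6-(benzoyloxy)-4,5-dihydroxy-3-oxocyclohex-1-en-1-yl]methyl benzoate
Product: 11 [(3R,4S,5S,6S)-6-(benzoyloxy)-3,4,5-trihydroxycyclohex-1-en-1-yl]methyl benzoate
Conditions: Me4NBH(OAc)3 (5 equiv), MeCN/AcOH 1:1, −30 °C
Reagents that add atoms: none
Why: Saksena–Evans hydroxyl-directed reduction: the reagent exchanges an acetate ligand for the axial O3 hydroxyl (the α-hydroxyl O4 on the same face can act in the same way) and delivers hydride intramolecularly to the C5 carbonyl from that face, so the new hydroxyl ends up anti to O3 and trans to O4. The electron-poor triacetoxyborohydride does not reduce the enone in the conjugate sense and leaves the esters alone at −30 °C.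

Step 9
Reactants: 11 [(3R,4S,5S,6S)-6-(benzoyloxy)-3,4,5-trihydroxycyclohex-1-en-1-yl]methyl benzoate
Product: 13 [(3R,4S,5S,6S)-5-(acetyloxy)-6-(benzoyloxy)-3,4-dihydroxycyclohex-1-en-1-yl]methyl benzoate, via cyclic orthoacetate 12 (not isolated)
Conditions: MeC(OMe)3 (1.3 equiv), CSA (5 mol %), MeCN, rt; then AcOH/H2O 4:1, rt
Reagents that add atoms: trimethyl orthoacetate, CC(OC)(OC)OC; water, O
Why: Acid-catalysed exchange of the orthoester with the cis O3/O4 pair gives the five-membered cyclic orthoacetate 12 (the trans O4/O5 pair cannot close a comparably unstrained ring), and mild aqueous acid then opens 12 through the 2-methyl-1,3-dioxolan-2-ylium ion and its hemiorthoester, a regioselective orthoester hydrolysis that is known to leave the ester on the axial oxygen of a cyclohexane cis-diol. O3 is the axial oxygen in the half-chair in which the C2 benzoate is pseudoaxial and avoids A(1,2) strain with C7, so the acetate should go to O3 while O4 and O5 stay free. No C–O bond at a stereocentre is broken.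

## Compound list

1 | 2-hydroxy-5-methoxybenzaldehyde | COc1ccc(O)c(C=O)c1 | starting material
2 | 2-(hydroxymethyl)-4-methoxyphenol | COc1ccc(O)c(CO)c1 | intermediate
3 | 2-(hydroxymethyl)-4,4-dimethoxycyclohexa-2,5-dien-1-one | O=C1C=CC(OC)(OC)C=C1CO | intermediate
4 | benzoyl chloride | O=C(Cl)c1ccccc1 | starting material
5 | (3,3-dimethoxy-6-oxocyclohexa-1,4-dien-1-yl)methyl benzoate | O=C1C=CC(OC)(OC)C=C1COC(=O)c1ccccc1 | intermediate
6 | [(6R)-6-hydroxy-3,3-dimethoxycyclohexa-1,4-dien-1-yl]methyl benzoate | C1=CC(OC)(OC)C=C(COC(=O)c2ccccc2)[C@@H]1O | intermediate
7 | [(6R)-6-(benzoyloxy)-3,3-dimethoxycyclohexa-1,4-dien-1-yl]methyl benzoate | C1=CC(OC)(OC)C=C(COC(=O)c2ccccc2)[C@@H]1OC(=O)c1ccccc1 | intermediate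
8 | cyclic osmate ester (hexavalent osmium, dioxo) spanning O3 and O4 of 9 | O=[Os]2(=O)O[C@H]1[C@@H](O2)C(OC)(OC)C=C(COC(=O)c3ccccc3)[C@@H]1OC(=O)c1ccccc1 | intermediate
9 | [(4R,5S,6S)-6-(benzoyloxy)-4,5-dihydroxy-3,3-dimethoxycyclohex-1-en-1-yl]methyl benzoate | O[C@H]1[C@@H](O)C(OC)(OC)C=C(COC(=O)c2ccccc2)[C@@H]1OC(=O)c1ccccc1 | intermediate
10 | [(4R,5S,6S)-6-(benzoyloxy)-4,5-dihydroxy-3-oxocyclohex-1-en-1-yl]methyl benzoate | O[C@H]1[C@@H](O)C(=O)C=C(COC(=O)c2ccccc2)[C@@H]1OC(=O)c1ccccc1 | intermediate
11 | [(3R,4S,5S,6S)-6-(benzoyloxy)-3,4,5-trihydroxycyclohex-1-en-1-yl]methyl benzoate | O[C@H]1[C@@H](O)[C@H](O)C=C(COC(=O)c2ccccc2)[C@@H]1OC(=O)c1ccccc1 | intermediate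
12 | cyclic orthoacetate of 11: O3,O4-(1-methoxyethylidene) derivative, mixture of epimers at the orthoester carbon | COC1(C)O[C@H]2[C@@H](O1)[C@H](O)C=C(COC(=O)c1ccccc1)[C@@H]2OC(=O)c1ccccc1 | intermediate
13 | [(3R,4S,5S,6S)-5-(acetyloxy)-6-(benzoyloxy)-3,4-dihydroxycyclohex-1-en-1-yl]methyl benzoate | CC(=O)O[C@H]1[C@@H](O)[C@H](O)C=C(COC(=O)c2ccccc2)[C@@H]1OC(=O)c1ccccc1 | target

## Step count and least certain steps

Total step count: 9. Longest linear sequence: 9 steps (1 to 13); benzoyl chloride 4 is used as bought.

**Step 6 (key step).** The most likely failure is poor site selectivity: osmylation of the trisubstituted C1=C6 alkene could compete because OsO4 is electrophilic and extra alkyl substitution raises alkene reactivity, which may offset the steric and inductive handicap of that alkene. Over-oxidation of the remaining alkene and base-promoted drift of the O2 benzoate to O3 are secondary risks. Facial selectivity is less of a worry because only the C2 ester differentiates the faces.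

The fallback replaces electronic differentiation by steric shielding and moves the O7 benzoylation behind the key step. It sets out from 3 and comes back at 10.
- Alcohol 3 is tritylated (Ph3CCl, pyridine) to 4,4-dimethoxy-2-[(triphenylmethoxy)methyl]cyclohexa-2,5-dien-1-one F1.
- F1 is reduced under the conditions of step 4 to (1R)-4,4-dimethoxy-2-[(triphenylmethoxy)methyl]cyclohexa-2,5-dien-1-ol F2.
- F2 is benzoylated with 4 to (1R)-4,4-dimethoxy-2-[(triphenylmethoxy)methyl]cyclohexa-2,5-dien-1-yl benzoate F3.
- OsO4/NMO on F3, where the very large trityl ether sits directly on the competing alkene, should give (1S,5R,6S)-5,6-dihydroxy-4,4-dimethoxy-2-[(triphenylmethoxy)methyl]cyclohex-2-en-1-yl benzoate F4.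
- Cold aqueous CF3CO2H removes trityl ether and ketal together to give (1S,5R,6S)-5,6-dihydroxy-2-(hydroxymethyl)-4-oxocyclohex-2-en-1-yl benzoate F5.
- Selective benzoylation of the primary hydroxyl of F5 with 4 (1.05 equiv, 2,4,6-collidine, CH2Cl2, −40 °C) returns to 10.

**Step 4.** The catalyst may discriminate poorly between the two flanks of the carbonyl, since both are sp2 carbons and differ only in the α-substituent, giving low enantiomeric purity. Boron Lewis acids may also trigger loss of methanol from the ketal and aromatisation.

The fallback is a resolution instead of an asymmetric reduction. It sets out from 5 and comes back at 6.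
- Luche reduction of 5 (NaBH4, CeCl3·7H2O, MeOH, −78 °C) gives racemic (6-hydroxy-3,3-dimethoxycyclohexa-1,4-dien-1-yl)methyl benzoate F6.
- Candida antarctica lipase B with vinyl acetate in tert-butyl methyl ether should acetylate the (R)-enantiomer, following the usual empirical rule for lipase acylation of secondary alcohols with the substituted C1 flank as the large group. This gives [(6R)-6-(acetyloxy)-3,3-dimethoxycyclohexa-1,4-dien-1-yl]methyl benzoate F7 and leaves [(6S)-6-hydroxy-3,3-dimethoxycyclohexa-1,4-dien-1-yl]methyl benzoate F8, which is separated.
- The same lipase with n-butanol removes the acetyl group of F7 under neutral conditions without touching the benzoate and gives 6.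
- F8 can be oxidised back to 5 with MnO2 and recycled.

**Step 8.** Poor facial selectivity is the main risk: if the ring prefers the half-chair with O3 equatorial, the boron-bound hydride cannot reach C5 and an undirected reduction could give the all-cis triol. Elimination of O3 in the acidic medium is a second risk.

The fallback uses steric approach control followed by inversion. It sets out from 10 and comes back at 11.
- 2,2-Dimethoxypropane and PPTS give the O3,O4-isopropylidene derivative of enone 10 F9.
- Luche reduction (NaBH4, CeCl3·7H2O, MeOH, −78 °C), with hydride approaching anti to the acetonide, should give the C5-epimeric allylic alcohol with O5 cis to O4 F10.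
- Mitsunobu reaction with chloroacetic acid (PPh3, DIAD) inverts C5 and gives the O5 chloroacetate with O5 trans to O4 F11.
- Thiourea and NaHCO3 in ethanol remove the chloroacetyl group selectively to give the O3,O4-isopropylidene derivative of triol 11 F12.
- Aqueous acetic acid removes the acetonide and gives 11.

**Step 9.** The orthoester may open toward O4 if the other half-chair (O4 axial) is populated, the acetyl group may migrate from O3 to O4 during work-up, and O5 may be drawn into mixed orthoester formation and pick up some acetate.

The fallback blocks O4 and O5 instead of relying on conformation. It sets out from 11 and comes back at 13.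
- Butane-2,3-dione, trimethyl orthoformate and CSA in methanol bridge only the trans-diequatorial O4/O5 pair, giving the O4,O5-butane-2,3-diacetal of 11 (2,3-dimethoxybutane-2,3-diyl bridge, both methoxy groups axial) F13.
- Ac2O, pyridine and DMAP acetylate the only free hydroxyl to give the O3 acetate of that diacetal F14.
- CF3CO2H/H2O 9:1 at room temperature removes the diacetal and gives 13.

## Further compounds

F1 | step 6 | 4,4-dimethoxy-2-[(triphenylmethoxy)methyl]cyclohexa-2,5-dien-1-one | O=C1C=CC(OC)(OC)C=C1COC(c1ccccc1)(c1ccccc1)c1ccccc1
F2 | step 6 | (1R)-4,4-dimethoxy-2-[(triphenylmethoxy)methyl]cyclohexa-2,5-dien-1-ol | C1=CC(OC)(OC)C=C(COC(c2ccccc2)(c2ccccc2)c2ccccc2)[C@@H]1O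
F3 | step 6 | (1R)-4,4-dimethoxy-2-[(triphenylmethoxy)methyl]cyclohexa-2,5-dien-1-yl benzoate | C1=CC(OC)(OC)C=C(COC(c2ccccc2)(c2ccccc2)c2ccccc2)[C@@H]1OC(=O)c1ccccc1
F4 | step 6 | (1S,5R,6S)-5,6-dihydroxy-4,4-dimethoxy-2-[(triphenylmethoxy)methyl]cyclohex-2-en-1-yl benzoate | O[C@H]1[C@@H](O)C(OC)(OC)C=C(COC(c2ccccc2)(c2ccccc2)c2ccccc2)[C@@H]1OC(=O)c1ccccc1
F5 | step 6 | (1S,5R,6S)-5,6-dihydroxy-2-(hydroxymethyl)-4-oxocyclohex-2-en-1-yl benzoate | O[C@H]1[C@@H](O)C(=O)C=C(CO)[C@@H]1OC(=O)c1ccccc1
F6 | step 4 | (6-hydroxy-3,3-dimethoxycyclohexa-1,4-dien-1-yl)methyl benzoate, racemic | OC1C=CC(OC)(OC)C=C1COC(=O)c1ccccc1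
F7 | step 4 | [(6R)-6-(acetyloxy)-3,3-dimethoxycyclohexa-1,4-dien-1-yl]methyl benzoate | C1=CC(OC)(OC)C=C(COC(=O)c2ccccc2)[C@@H]1OC(C)=O
F8 | step 4 | [(6S)-6-hydroxy-3,3-dimethoxycyclohexa-1,4-dien-1-yl]methyl benzoate | C1=CC(OC)(OC)C=C(COC(=O)c2ccccc2)[C@H]1O
F9 | step 8 | O3,O4-isopropylidene derivative of enone 10 | CC1(C)O[C@H]2[C@@H](O1)C(=O)C=C(COC(=O)c1ccccc1)[C@@H]2OC(=O)c1ccccc1
F10 | step 8 | C5-epimeric allylic alcohol of the acetonide, O5 cis to O4 | CC1(C)O[C@H]2[C@@H](O1)[C@@H](O)C=C(COC(=O)c1ccccc1)[C@@H]2OC(=O)c1ccccc1
F11 | step 8 | O5 chloroacetate of the acetonide, O5 trans to O4 | CC1(C)O[C@H]2[C@@H](O1)[C@H](OC(=O)CCl)C=C(COC(=O)c1ccccc1)[C@@H]2OC(=O)c1ccccc1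
F12 | step 8 | O3,O4-isopropylidene derivative of triol 11 | CC1(C)O[C@H]2[C@@H](O1)[C@H](O)C=C(COC(=O)c1ccccc1)[C@@H]2OC(=O)c1ccccc1
F13 | step 9 | O4,O5-butane-2,3-diacetal of triol 11, both methoxy groups axial | O[C@H]1[C@H]2O[C@](C)(OC)[C@@](C)(OC)O[C@@H]2C=C(COC(=O)c2ccccc2)[C@@H]1OC(=O)c1ccccc1
F14 | step 9 | O3 acetate of the O4,O5-butane-2,3-diacetal | CC(=O)O[C@H]1[C@H]2O[C@](C)(OC)[C@@](C)(OC)O[C@@H]2C=C(COC(=O)c2ccccc2)[C@@H]1OC(=O)c1ccccc1
A1 | alternative 1 | 4-bromo-7-oxabicyclo[4.1.0]hept-4-ene-2,3-diol, epoxide syn to both hydroxyls | O[C@H]1[C@H]2O[C@H]2C=C(Br)[C@H]1O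
A2 | alternative 1 | (1S,2S)-3-bromocyclohexa-3,5-diene-1,2-diol | O[C@H]1C=CC=C(Br)[C@H]1O
A3 | alternative 2 | methyl 7-(tert-butyldimethylsilyloxy)-4-hydroxy-2,2-dimethyl-3a,4,7,7a-tetrahydro-1,3-benzodioxole-5-carboxylate, target configuration at C2 to C5 | CC1(C)O[C@H]2[C@@H](O1)[C@H](O[Si](C)(C)C(C)(C)C)C=C(C(=O)OC)[C@@H]2O
A4 | alternative 2 | methyl (E)-4-(tert-butyldimethylsilyloxy)-4-(5-formyl-2,2-dimethyl-1,3-dioxolan-4-yl)but-2-enoate, D-arabino configuration | CC1(C)O[C@H](C=O)[C@@H](O1)[C@H](O[Si](C)(C)C(C)(C)C)/C=C/C(=O)OC
A5 | alternative 2 | D-arabinose, open-chain form | O=C[C@@H](O)[C@H](O)[C@H](O)CO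
A6 | alternative 3 | cyclohexanone with C1 ketone, C6 methylene, free C5 hydroxyl, O2 4-methoxybenzyl ether and O3,O4 acetonide | CC1(C)O[C@H]2[C@@H](O1)[C@H](O)CC(=O)[C@@H]2OCc1ccc(OC)cc1
A7 | alternative 3 | methyl 6-deoxy-2,3-O-isopropylidene-4-O-(4-methoxybenzyl)-α-L-lyxo-hex-5-enopyranoside | CO[C@@H]1OC(=C)[C@H](OCc2ccc(OC)cc2)[C@H]3OC(C)(C)O[C@@H]13
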